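Ring C of the target is cut at three bonds around its carbonyl. C4 lies between C4a of ring A and C3, and O1 bridges C8a and C2. C4 can therefore be carbon monoxide, ring A with O1 an ortho-iodophenol, and C2, C3 with ring B a terminal arylacetylene. One palladium-catalysed carbonylative coupling in diethylamine joins the three pieces, makes C4a–C4, C4–C3 and O1–C2, and closes ring C as the flavone with the full carbon skeleton. The precursors are a 2-iodophenol bearing a MOM ether para to iodine and a MOM-protected 3,5-diprenyl-4-hydroxyphenylacetylene. A ligand-controlled copper hydride 1,4-reduction then sets (S)-C2, and mild acid frees both phenols.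

Key step: step 5

Assumption: (S)-DTBM-SEGPHOS is taken to be the ligand antipode that sends hydride to the Re face of C2, by analogy with β-substituted cyclic enones; if a trial run shows the opposite sense, the equally available (R)-ligand is used and nothing else changes.

Step 1
Reactants: 1 4-iodophenol; 2 1-bromo-3-methylbut-2-ene (prenyl bromide)
Product: 3 4-iodo-2,6-bis(3-methylbut-2-enyl)phenol
Conditions: aq KOH (3 equiv), 2 (2.5 equiv), H2O, rt
Reagents that add atoms: none
Why: This is phenoxide C-alkylation in water, a known o,o'-diprenylation of para-halophenols, in which hydrogen bonding shields the phenoxide oxygen, iodine blocks the para carbon, and SN2 attack at the primary carbon of 2 places unbranched prenyl groups on both ortho carbons.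

Step 2
Reactants: 3 4-iodo-2,6-bis(3-methylbut-2-enyl)phenol
Product: 4 5-iodo-2-(methoxymethoxy)-1,3-bis(3-methylbut-2-enyl)benzene
Conditions: NaH, MOMCl, THF–DMF, 0 °C to rt
Reagents that add atoms: chloromethyl methyl ether (MOMCl), COCCl
Why: This is a Williamson-type etherification in which the small, very reactive chloromethyl ether should alkylate the hindered sodium phenoxide cleanly while the aryl iodide and the alkenes stay untouched.

Step 3
Reactants: 4 5-iodo-2-(methoxymethoxy)-1,3-bis(3-methylbut-2-enyl)benzene; 5 ethynyl(trimethyl)silane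
Product: 7 5-ethynyl-2-(methoxymethoxy)-1,3-bis(3-methylbut-2-enyl)benzene, via trimethylsilyl alkyne 6 (not isolated)
Conditions: PdCl2(PPh3)2 (2 mol %), CuI (4 mol %), Et3N, THF, rt, argon; then K2CO3, MeOH, rt
Reagents that add atoms: none
Why: A Sonogashira coupling of an aryl iodide with no ortho substituent is followed by base-catalysed methanolysis of the C–Si bond in the same flask, two standard operations that spare the MOM ether and the trisubstituted alkenes.

Step 4
Reactants: 8 4-iodobenzene-1,3-diol (4-iodoresorcinol)
Product: 9 2-iodo-5-(methoxymethoxy)phenol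
Conditions: NaH (2.2 equiv), DMF, 0 °C; MOMCl (1.0 equiv), −20 to 0 °C; aq NH4Cl
Reagents that add atoms: chloromethyl methyl ether (MOMCl), COCCl
Why: This is a site-selective Williamson-type O-alkylation of the resorcinol dianion, in which the phenoxide para to iodine is both the more basic and the less hindered oxygen, so one equivalent of MOMCl should react there and leave the oxygen next to iodine free for ring closure.

Step 5
Reactants: 9 2-iodo-5-(methoxymethoxy)phenol; 10 carbon monoxide; 7 5-ethynyl-2-(methoxymethoxy)-1,3-bis(3-methylbut-2-enyl)benzene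
Product: 13 7-(methoxymethoxy)-2-[4-(methoxymethoxy)-3,5-bis(3-methylbut-2-enyl)phenyl]chromen-4-one, via hydroxyaryl ynone 11 (not isolated), via diethylamino enaminone 12 (not isolated)
Conditions: PdCl2(dppf) (3 mol %), CO (20 bar), Et2NH (solvent), 120 °C, autoclave, no copper salt
Reagents that add atoms: diethylamine, CCNCC (its atoms are held only in intermediate 12 and leave again on ring closure)
Why: Zerovalent palladium, generated from PdCl2(dppf) in the amine, adds to the C–I bond of 9, migratory insertion of CO gives an aroyl complex of divalent palladium, and transfer of the acetylide of 7 followed by reductive elimination forms C4a–C4 and C4–C3 in ynone 11. Diethylamine adds to the alkyne carbon that becomes C2 to give the push–pull enaminone 12, and the ortho phenol then displaces the amine by a 6-endo-trig addition–elimination (formally the 6-endo-dig closure of 11), which forms O1–C2 and closes ring C. The closest known reaction type is the carbonylative Sonogashira annulation of ortho-iodophenols with terminal arylacetylenes to flavones in a secondary amine, so this is a known reaction on a new pair of partners. No stereocenter is created, since C2 stays trigonal. Carbonylative coupling must win over direct coupling, which would end in a 2-arylbenzofuran, and this is secured by the absence of copper, by CO pressure and by the electron-rich aryl–palladium bond of ring A, which takes up CO quickly. 6-endo closure must win over 5-exo closure to an aurone, and this is secured by the amine adduct, in which C2 is the only electrophilic carbon, while the single free hydroxyl ortho to iodine, the two MOM ethers and the unactivated prenyl alkenes leave no other site to react.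

Step 6
Reactants: 13 7-(methoxymethoxy)-2-[4-(methoxymethoxy)-3,5-bis(3-methylbut-2-enyl)phenyl]chromen-4-one
Product: 15 (2S)-7-(methoxymethoxy)-2-[4-(methoxymethoxy)-3,5-bis(3-methylbut-2-enyl)phenyl]-2,3-dihydrochromen-4-one, via silyl enol ether 14 (not isolated)
Conditions: Cu(OAc)2 (5 mol %), (S)-DTBM-SEGPHOS (5.5 mol %), (EtO)2MeSiH (3 equiv), toluene, 0 °C to rt; then 1 M aq HCl, THF, 0 °C, brief
Reagents that add atoms: diethoxy(methyl)silane, CCO[SiH](C)OCC (its silyl group is held only in intermediate 14 and is lost in the quench)
Why: This is an asymmetric copper hydride conjugate reduction (1,4-hydrosilylation), known for β,β-disubstituted cyclic enones and for 2-substituted chromones, in which the bisphosphine-bound copper hydride delivers hydride to the Re face of C2 and so sets (S)-C2 under catalyst control, silyl transfer traps the enolate as 14 so that neither over-reduction nor β-elimination of O1 follows, the isolated alkenes and MOM ethers are inert, and the cold acidic quench frees the ketone without base-induced opening of ring C.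

Step 7
Reactants: 15 (2S)-7-(methoxymethoxy)-2-[4-(methoxymethoxy)-3,5-bis(3-methylbut-2-enyl)phenyl]-2,3-dihydrochromen-4-one
Product: 16 (2S)-7-hydroxy-2-[4-hydroxy-3,5-bis(3-methylbut-2-enyl)phenyl]-2,3-dihydrochromen-4-one (abyssinone-IV)
Conditions: HCl (0.5 M), MeOH–THF, rt, stopped at full conversion; pH 6–7 phosphate buffer
Reagents that add atoms: none
Why: This is acid-catalysed acetal exchange (MOM solvolysis) with methanol as the formaldehyde acceptor, common practice for ortho-prenylated phenols, in which dilute acid, room temperature and a prompt neutral quench should keep the prenyl groups from closing to chromans, and C2 should hold because flavanones lose their configuration mainly by base-induced opening to the chalcone.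

Compound list
1 | 4-iodophenol | Oc1ccc(I)cc1 | starting material
2 | 1-bromo-3-methylbut-2-ene (prenyl bromide) | CC(C)=CCBr | starting material
3 | 4-iodo-2,6-bis(3-methylbut-2-enyl)phenol | CC(C)=CCc1cc(I)cc(CC=C(C)C)c1O | intermediate
4 | 5-iodo-2-(methoxymethoxy)-1,3-bis(3-methylbut-2-enyl)benzene | CC(C)=CCc1cc(I)cc(CC=C(C)C)c1OCOC | intermediate
5 | ethynyl(trimethyl)silane | C#C[Si](C)(C)C | starting material
6 | {[4-(methoxymethoxy)-3,5-bis(3-methylbut-2-enyl)phenyl]ethynyl}trimethylsilane | CC(C)=CCc1cc(C#C[Si](C)(C)C)cc(CC=C(C)C)c1OCOC | intermediate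
7 | 5-ethynyl-2-(methoxymethoxy)-1,3-bis(3-methylbut-2-enyl)benzene | CC(C)=CCc1cc(C#C)cc(CC=C(C)C)c1OCOC | intermediate
8 | 4-iodobenzene-1,3-diol (4-iodoresorcinol) | Oc1ccc(I)c(O)c1 | starting material
9 | 2-iodo-5-(methoxymethoxy)phenol | Oc1cc(OCOC)ccc1I | intermediate
10 | carbon monoxide | [C-]#[O+] | starting material
11 | 1-[2-hydroxy-4-(methoxymethoxy)phenyl]-3-[4-(methoxymethoxy)-3,5-bis(3-methylbut-2-enyl)phenyl]prop-2-yn-1-one | COCOc1ccc(C(=O)C#Cc2cc(CC=C(C)C)c(OCOC)c(CC=C(C)C)c2)c(O)c1 | intermediate
12 | 3-(diethylamino)-1-[2-hydroxy-4-(methoxymethoxy)phenyl]-3-[4-(methoxymethoxy)-3,5-bis(3-methylbut-2-enyl)phenyl]prop-2-en-1-one (push–pull alkene, geometry not fixed) | COCOc1ccc(C(=O)C=C(N(CC)CC)c2cc(CC=C(C)C)c(OCOC)c(CC=C(C)C)c2)c(O)c1 | intermediate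
13 | 7-(methoxymethoxy)-2-[4-(methoxymethoxy)-3,5-bis(3-methylbut-2-enyl)phenyl]chromen-4-one | CC(C)=CCc1cc(-c2cc(=O)c3ccc(OCOC)cc3o2)cc(CC=C(C)C)c1OCOC | intermediate
14 | (2S)-4-{[diethoxy(methyl)silyl]oxy}-7-(methoxymethoxy)-2-[4-(methoxymethoxy)-3,5-bis(3-methylbut-2-enyl)phenyl]-2H-chromene | CC(C)=CCc1cc([C@@H]2C=C(O[Si](C)(OCC)OCC)c3ccc(OCOC)cc3O2)cc(CC=C(C)C)c1OCOC | intermediate
15 | (2S)-7-(methoxymethoxy)-2-[4-(methoxymethoxy)-3,5-bis(3-methylbut-2-enyl)phenyl]-2,3-dihydrochromen-4-one | CC(C)=CCc1cc([C@@H]2CC(=O)c3ccc(OCOC)cc3O2)cc(CC=C(C)C)c1OCOC | intermediate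
16 | (2S)-7-hydroxy-2-[4-hydroxy-3,5-bis(3-methylbut-2-enyl)phenyl]-2,3-dihydrochromen-4-one (abyssinone-IV) | CC(C)=CCc1cc([C@@H]2CC(=O)c3ccc(O)cc3O2)cc(CC=C(C)C)c1O | target

Total step count: 7
Longest linear sequence: 6 steps (steps 1, 2, 3, 5, 6, 7)

Steps most likely to fail

**Step 5.**
- What may go wrong is coupling without uptake of CO followed by closure to a five-membered oxygen ring, capture of the aroyl–palladium complex by the amine, or 5-exo closure.
- The fallback sets out from 9 and 7 and comes back at ynone 11, which is then closed to 13. Ring C is built in stages, and C4 comes from DMF and not from CO.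
- Iodine–magnesium exchange on 9 (i-PrMgCl·LiCl, two equivalents, the first spent on the phenol, THF, 0 °C to rt) and a DMF quench should give 2-hydroxy-4-(methoxymethoxy)benzaldehyde F1.
- The lithium acetylide of 7 (n-BuLi, THF, −78 °C) adds to the lithium phenoxide of the aldehyde to give the racemic propargylic alcohol F2.
- MnO2 in CH2Cl2 oxidises this alcohol to 11, now isolated, and Et2NH in EtOH at reflux closes ring C through 12 to 13.

**Step 6.**
- What may go wrong is slow hydride transfer to the electron-rich vinylogous ester, poor facial selectivity, or β-elimination of the ring oxygen from the copper enolate before silyl transfer, which would erode the configuration.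
- The fallback sets out from 13 and comes back at 15. It replaces asymmetric induction by resolution.
- The smaller and more reactive hydride made from Cu(OAc)2, 1,2-bis(diphenylphosphino)benzene and (EtO)2MeSiH in toluene should reduce 13 through the racemic silyl enol ether F3 to the racemic bis-MOM flavanone F4 after the same cold acidic quench.
- A kinetic resolution by Noyori asymmetric transfer hydrogenation follows, a known route to enantiopure flavanones (RuCl(p-cymene)[(R,R)-TsDPEN], HCO2H–Et3N, EtOAc, rt).
- It should reduce the (2R)-ketone to the cis-(2R,4R)-flavan-4-ol F5 and leave the (2S)-ketone 15. Chromatography separates the ketone from the alcohol.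

**Step 4.**
- What may go wrong is poor site selectivity between the two phenoxides, or double alkylation.
- The fallback sets out from 8 and comes back at 13. Protection is put off until ring closure has used up the oxygen next to iodine, so no choice between two hydroxyls remains.
- Ac2O and pyridine turn 8 into 4-iodo-1,3-phenylene diacetate F6.
- F6 then enters the known acetate variant of the carbonylative annulation with 7 and 10 (PdCl2(PPh3)2, dppp, thiourea, Et2NH, DBU, CO 1 bar, 40 °C). The amine strips both acetyl groups in the flask.
- The only phenol left in the 7-hydroxyflavone F7 is capped with MOMCl and i-Pr2NEt in CH2Cl2 to give 13.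

Further compounds
F1 | step 5 | 2-hydroxy-4-(methoxymethoxy)benzaldehyde | COCOc1ccc(C=O)c(O)c1
F2 | step 5 | racemic 1-[2-hydroxy-4-(methoxymethoxy)phenyl]-3-[4-(methoxymethoxy)-3,5-bis(3-methylbut-2-enyl)phenyl]prop-2-yn-1-ol | COCOc1ccc(C(O)C#Cc2cc(CC=C(C)C)c(OCOC)c(CC=C(C)C)c2)c(O)c1
F3 | step 6 | racemic 4-{[diethoxy(methyl)silyl]oxy}-7-(methoxymethoxy)-2-[4-(methoxymethoxy)-3,5-bis(3-methylbut-2-enyl)phenyl]-2H-chromene | CC(C)=CCc1cc(C2C=C(O[Si](C)(OCC)OCC)c3ccc(OCOC)cc3O2)cc(CC=C(C)C)c1OCOC
F4 | step 6 | racemic 7-(methoxymethoxy)-2-[4-(methoxymethoxy)-3,5-bis(3-methylbut-2-enyl)phenyl]-2,3-dihydrochromen-4-one | CC(C)=CCc1cc(C2CC(=O)c3ccc(OCOC)cc3O2)cc(CC=C(C)C)c1OCOC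
F5 | step 6 | (2R,4R)-7-(methoxymethoxy)-2-[4-(methoxymethoxy)-3,5-bis(3-methylbut-2-enyl)phenyl]-3,4-dihydro-2H-chromen-4-ol | CC(C)=CCc1cc([C@H]2C[C@@H](O)c3ccc(OCOC)cc3O2)cc(CC=C(C)C)c1OCOC
F6 | step 4 | 4-iodo-1,3-phenylene diacetate | CC(=O)Oc1ccc(I)c(OC(C)=O)c1
F7 | step 4 | 7-hydroxy-2-[4-(methoxymethoxy)-3,5-bis(3-methylbut-2-enyl)phenyl]chromen-4-one | CC(C)=CCc1cc(-c2cc(=O)c3ccc(O)cc3o2)cc(CC=C(C)C)c1OCOC
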